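**Assumption:** atom labels C1–C15 follow germacrane numbering (C6 lactone carbinol, C7 ring-fusion CH, C8 ester carbon, C9 free carbinol, C10=C1 Z-alkene, C4–C5 epoxide, C11=C13 exocyclic methylene, C12 lactone carbonyl).

## Retrosynthetic overview

1. Final operations: acylate the C8 hydroxyl with 3-methylbut-2-enoic acid, then remove the C9 4-methoxybenzyl (PMB) ether oxidatively.
2. Key disconnection C7–C8: C7, the β-carbon of a 3-(bromomethyl)butenolide, is made nucleophilic as an allylindium (homoenolate-type) and adds to the C8 aldehyde. This one step closes the ten-membered ring, sets C7 and C8 and unveils the exocyclic methylene.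
3. Butenolide: ester of the C6 carbinol with 2-(bromomethyl)acrylic acid, closed by metathesis onto a C7 vinyl group. C6 and the 4,5-epoxide come from one-pot asymmetric vinylation and directed epoxidation of an enal.
4. Chain: Z-selective Wittig of a geranyl acetate-derived ylide (C1–C6) with an L-glycerate-derived α-alkoxy methyl ketone (C8–C10, carries C9). The 4-methoxybenzylidene acetal is then opened to C9-OPMB and C8-OH.
5. Ring order: epoxide, then butenolide, then the ten-membered carbocycle.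

## Route

**Step 1**
Reactants: 1 geranyl acetate [(2E)-3,7-dimethylocta-2,6-dien-1-yl acetate]
Product: 3 (2E)-6-hydroxy-3-methylhex-2-en-1-yl acetate, via aldehyde 2 (not isolated)
Conditions: O3 (1.0 equiv), pyridine, CH2Cl2, −78 °C; then NaBH4, MeOH, −78 → 0 °C
Reagents that add atoms: ozone, O=[O+][O-]
Why: Ozonolysis with reductive work-up cleaves the electron-rich terminal trisubstituted alkene in preference to the 2,3-alkene deactivated by the allylic acetate; no stereocenter is formed and the E geometry of the future C4=C5 bond is inherited from geraniol.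

**Step 2**
Reactants: 3 (2E)-6-hydroxy-3-methylhex-2-en-1-yl acetate
Product: 4 (2E)-6-iodo-3-methylhex-2-en-1-yl acetate
Conditions: I2, PPh3, imidazole, CH2Cl2, 0 → 25 °C
Reagents that add atoms: iodine, II
Why: Appel-type iodination (SN2 at the primary carbinol) that leaves the allylic acetate and the alkene untouched; no stereocenter involved.

**Step 3**
Reactants: 4 (2E)-6-iodo-3-methylhex-2-en-1-yl acetate
Product: 5 [(4E)-6-acetoxy-4-methylhex-4-en-1-yl]triphenylphosphonium iodide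
Conditions: PPh3, MeCN, 80 °C
Reagents that add atoms: triphenylphosphine, c1ccc(cc1)P(c1ccccc1)c1ccccc1
Why: SN2 quaternisation of PPh3 by the primary iodide (phosphonium salt formation); no stereocenter involved.

**Step 4**
Reactants: 6 methyl (4S)-2,2-dimethyl-1,3-dioxolane-4-carboxylate
Product: 7 methyl (4S)-2-(4-methoxyphenyl)-1,3-dioxolane-4-carboxylate (mixture at the acetal carbon)
Conditions: 4-MeOC6H4CH(OMe)2, camphorsulfonic acid (5 mol %), toluene, 60 °C, 150 mbar
Reagents that add atoms: 4-methoxybenzaldehyde dimethyl acetal, COc1ccc(cc1)C(OC)OC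
Why: Acid-catalysed transacetalisation driven by distilling off 2,2-dimethoxypropane; the chiral-pool carbinol centre (future C9) is not touched and the acetal-carbon mixture is irrelevant because that centre is destroyed in step 7.

**Step 5**
Reactants: 7 methyl (4S)-2-(4-methoxyphenyl)-1,3-dioxolane-4-carboxylate
Product: 9 1-[(4S)-2-(4-methoxyphenyl)-1,3-dioxolan-4-yl]ethan-1-one, via Weinreb amide 8 (not isolated)
Conditions: MeNH(OMe)·HCl, i-PrMgCl, THF, −20 °C; then MeMgBr, −20 → 0 °C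
Reagents that add atoms: methylmagnesium bromide, C[Mg]Br
Why: One-pot Weinreb ketone synthesis in which the chelated tetrahedral intermediate stops the Grignard addition at the methyl ketone; the α-alkoxy stereocenter is retained at low temperature.

**Step 6**
Reactants: 5 [(4E)-6-acetoxy-4-methylhex-4-en-1-yl]triphenylphosphonium iodide; 9 1-[(4S)-2-(4-methoxyphenyl)-1,3-dioxolan-4-yl]ethan-1-one
Product: 11 (2E,6Z)-7-[(4R)-2-(4-methoxyphenyl)-1,3-dioxolan-4-yl]-3-methylocta-2,6-dien-1-yl acetate, via ylide 10 (not isolated)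
Conditions: KN(SiMe3)2 (1.0 equiv), THF, −78 °C; then 9, −78 → 0 °C
Reagents that add atoms: none
Why: Wittig olefination of an α-alkoxy ketone with a salt-free non-stabilised ylide (Still-type Z-selective variant) places the oxygen-bearing carbon C9 cis to the ylide chain, giving the C10=C1 Z-alkene; C9 comes unchanged from the glycerate.

**Step 7**
Reactants: 11 (2E,6Z)-7-[(4R)-2-(4-methoxyphenyl)-1,3-dioxolan-4-yl]-3-methylocta-2,6-dien-1-yl acetate
Product: 12 (2E,6Z,8R)-8-[(4-methoxyphenyl)methoxy]-3,7-dimethylnona-2,6-diene-1,9-diol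
Conditions: i-Bu2AlH (5 equiv), CH2Cl2, −78 → 0 °C
Reagents that add atoms: none
Why: Regioselective reductive opening of the 4-methoxybenzylidene acetal (aluminium binds the less hindered primary oxygen, so the PMB group stays on the secondary C9 oxygen) with concurrent reductive removal of the acetate; no stereocenter is changed.

**Step 8**
Reactants: 12 (2E,6Z,8R)-8-[(4-methoxyphenyl)methoxy]-3,7-dimethylnona-2,6-diene-1,9-diol
Product: 13 (2E,6Z,8R)-9-hydroxy-8-[(4-methoxyphenyl)methoxy]-3,7-dimethylnona-2,6-dienal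
Conditions: MnO2, CH2Cl2, 25 °C
Reagents that add atoms: none
Why: Chemoselective allylic oxidation: MnO2 converts only the allylic primary alcohol into the E-enal and leaves the saturated C8 alcohol alone.

**Step 9**
Reactants: 13 (2E,6Z,8R)-9-hydroxy-8-[(4-methoxyphenyl)methoxy]-3,7-dimethylnona-2,6-dienal
Product: 14 (2E,6Z,8R)-8-[(4-methoxyphenyl)methoxy]-3,7-dimethyl-9-[(triethylsilyl)oxy]nona-2,6-dienal
Conditions: Et3SiCl, imidazole, CH2Cl2, 0 °C
Reagents that add atoms: chlorotriethylsilane, CC[Si](Cl)(CC)CC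
Why: Silyl ether formation on the only free hydroxyl, masking C8 during the organozinc, acylation and metathesis steps.

**Step 10**
Reactants: 14 (2E,6Z,8R)-8-[(4-methoxyphenyl)methoxy]-3,7-dimethyl-9-[(triethylsilyl)oxy]nona-2,6-dienal
Product: 16 (1S)-1-[(2R,3R)-3-{(3Z,5R)-5-[(4-methoxyphenyl)methoxy]-4-methyl-6-[(triethylsilyl)oxy]hex-3-en-1-yl}-3-methyloxiran-2-yl]prop-2-en-1-ol, via dienol zinc alkoxide 15 (not isolated)
Conditions: Zn(CH=CH2)2 (1.6 equiv), (−)-MIB [(2S)-3-exo-morpholinoisoborneol] (5 mol %), toluene/hexane, −20 → 0 °C; then t-BuOOH (2 equiv), Ti(OiPr)4 (20 mol %), 0 °C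
Reagents that add atoms: divinylzinc, C=C[Zn]C=C; tert-butyl hydroperoxide, CC(C)(C)OO
Why: Amino-alcohol-catalysed enantioselective vinylzinc addition to the enal (Si-face delivery with (−)-MIB sets 6S) followed by titanium-mediated alkoxide-directed epoxidation, in which A(1,3) strain with the cis C4 methyl fixes the H-eclipsed conformer and gives the threo 4R,5R epoxide; only the allylic trisubstituted alkene reacts.

**Step 11**
Reactants: 16 (1S)-1-[(2R,3R)-3-{(3Z,5R)-5-[(4-methoxyphenyl)methoxy]-4-methyl-6-[(triethylsilyl)oxy]hex-3-en-1-yl}-3-methyloxiran-2-yl]prop-2-en-1-ol; 17 2-(bromomethyl)prop-2-enoic acid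
Product: 18 (1S)-1-[(2R,3R)-3-{(3Z,5R)-5-[(4-methoxyphenyl)methoxy]-4-methyl-6-[(triethylsilyl)oxy]hex-3-en-1-yl}-3-methyloxiran-2-yl]prop-2-en-1-yl 2-(bromomethyl)prop-2-enoate
Conditions: N,N'-diisopropylcarbodiimide, DMAP (10 mol %), CH2Cl2, −10 → 0 °C
Reagents that add atoms: none
Why: Steglich-type carbodiimide esterification acylates the C6 oxygen with retention of configuration; low temperature and little DMAP limit attack on the allylic bromide.

**Step 12**
Reactants: 18 (1S)-1-[(2R,3R)-3-{(3Z,5R)-5-[(4-methoxyphenyl)methoxy]-4-methyl-6-[(triethylsilyl)oxy]hex-3-en-1-yl}-3-methyloxiran-2-yl]prop-2-en-1-yl 2-(bromomethyl)prop-2-enoate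
Product: 19 (5S)-3-(bromomethyl)-5-[(2R,3R)-3-{(3Z,5R)-5-[(4-methoxyphenyl)methoxy]-4-methyl-6-[(triethylsilyl)oxy]hex-3-en-1-yl}-3-methyloxiran-2-yl]furan-2(5H)-one
Conditions: second-generation Hoveyda–Grubbs catalyst (5 mol %), toluene (0.005 M), 80 °C
Reagents that add atoms: none
Why: Ring-closing metathesis between the acrylate and the vinyl group forms the five-membered butenolide (C7=C11) with loss of ethene; the trisubstituted alkenes, epoxide and allylic bromide are spectators and no stereocenter is touched.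

**Step 13**
Reactants: 19 (5S)-3-(bromomethyl)-5-[(2R,3R)-3-{(3Z,5R)-5-[(4-methoxyphenyl)methoxy]-4-methyl-6-[(triethylsilyl)oxy]hex-3-en-1-yl}-3-methyloxiran-2-yl]furan-2(5H)-one
Product: 20 (5S)-3-(bromomethyl)-5-[(2R,3R)-3-{(3Z,5R)-6-hydroxy-5-[(4-methoxyphenyl)methoxy]-4-methylhex-3-en-1-yl}-3-methyloxiran-2-yl]furan-2(5H)-one
Conditions: HF·pyridine, THF, 0 °C
Reagents that add atoms: none
Why: Fluoride-mediated cleavage of the primary triethylsilyl ether under mildly acidic, non-nucleophilic conditions that spare the epoxide, PMB ether and allylic bromide.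

**Step 14**
Reactants: 20 (5S)-3-(bromomethyl)-5-[(2R,3R)-3-{(3Z,5R)-6-hydroxy-5-[(4-methoxyphenyl)methoxy]-4-methylhex-3-en-1-yl}-3-methyloxiran-2-yl]furan-2(5H)-one
Product: 21 (2R,3Z)-6-{(2R,3R)-3-[(2S)-4-(bromomethyl)-5-oxo-2,5-dihydrofuran-2-yl]-2-methyloxiran-2-yl}-2-[(4-methoxyphenyl)methoxy]-3-methylhex-3-enal
Conditions: Dess–Martin periodinane, NaHCO3, CH2Cl2, 0 → 25 °C
Reagents that add atoms: none
Why: Buffered Dess–Martin oxidation gives the α-alkoxy aldehyde without epimerising C9 or moving the Z-alkene into conjugation; the aldehyde is used crude at once.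

**Step 15**
Reactants: 21 (2R,3Z)-6-{(2R,3R)-3-[(2S)-4-(bromomethyl)-5-oxo-2,5-dihydrofuran-2-yl]-2-methyloxiran-2-yl}-2-[(4-methoxyphenyl)methoxy]-3-methylhex-3-enal
Product: 23 (1(10)Z,4R,5R,6S,7R,8R,9R)-4,5-epoxy-8-hydroxy-9-[(4-methoxyphenyl)methoxy]germacra-1(10),11(13)-dien-12,6-olide, via allylindium 22 (not isolated)
Conditions: In powder (3 equiv), THF/H2O (4:1), 0.003 M (slow addition of 21), 25 °C
Reagents that add atoms: none
Why: Proposed new method: an intramolecular version of the known indium- or chromium-mediated Barbier allylation of aldehydes with 3-(bromomethyl)furan-2(5H)-ones, in which indium inserts into the C–Br bond so that the normally electrophilic lactone β-carbon C7 becomes the nucleophilic terminus of allylindium 22 (a homoenolate equivalent) and adds to the C8 aldehyde through a six-membered chair transition state with allyl transposition, closing the ten-membered ring and unveiling the exocyclic methylene in one event; C7 is set by attack anti to the C5 substituent on C6 (trans lactone), C8 by the ring-locked E-allyl geometry with the aldehyde substituent equatorial (7,8-anti) reinforced by indium chelation to the C9 PMB ether (8,9-syn), all three elements converging on 7R,8R, and the closest precedents are the intermolecular allylations with this bromide class and Barbier or Nozaki–Hiyama macrocyclisations to ten-membered germacranolides.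

**Step 16**
Reactants: 23 (1(10)Z,4R,5R,6S,7R,8R,9R)-4,5-epoxy-8-hydroxy-9-[(4-methoxyphenyl)methoxy]germacra-1(10),11(13)-dien-12,6-olide; 24 3-methylbut-2-enoic acid
Product: 25 (1(10)Z,4R,5R,6S,7R,8R,9R)-4,5-epoxy-9-[(4-methoxyphenyl)methoxy]-8-(3-methylbut-2-enoyloxy)germacra-1(10),11(13)-dien-12,6-olide
Conditions: N,N'-diisopropylcarbodiimide, DMAP, CH2Cl2, 0 → 25 °C
Reagents that add atoms: none
Why: Steglich esterification of the only free hydroxyl (C8) with retention; the carbodiimide route avoids the ketene pathway that deconjugates senecioyl chloride.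

**Step 17**
Reactants: 25 (1(10)Z,4R,5R,6S,7R,8R,9R)-4,5-epoxy-9-[(4-methoxyphenyl)methoxy]-8-(3-methylbut-2-enoyloxy)germacra-1(10),11(13)-dien-12,6-olide
Product: 26 (1(10)Z,4R,5R,6S,7R,8R,9R)-4,5-epoxy-9-hydroxy-8-(3-methylbut-2-enoyloxy)germacra-1(10),11(13)-dien-12,6-olide (target)
Conditions: DDQ, CH2Cl2/pH 7 phosphate buffer (10:1), 0 °C
Reagents that add atoms: none
Why: Oxidative PMB ether cleavage (single-electron oxidation, then hydrolysis of the oxocarbenium ion) under neutral conditions that avoid acid-induced transannular opening of the epoxide and leave both esters and the methylene lactone intact.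

## Compound list

1 | geranyl acetate, (2E)-3,7-dimethylocta-2,6-dien-1-yl acetate | CC(=O)OC/C=C(\C)CCC=C(C)C | starting material
2 | (2E)-3-methyl-6-oxohex-2-en-1-yl acetate (not isolated) | CC(=O)OC/C=C(\C)CCC=O | intermediate
3 | (2E)-6-hydroxy-3-methylhex-2-en-1-yl acetate | CC(=O)OC/C=C(\C)CCCO | intermediate
4 | (2E)-6-iodo-3-methylhex-2-en-1-yl acetate | CC(=O)OC/C=C(\C)CCCI | intermediate
5 | [(4E)-6-acetoxy-4-methylhex-4-en-1-yl]triphenylphosphonium iodide | CC(=O)OC/C=C(\C)CCC[P+](c1ccccc1)(c1ccccc1)c1ccccc1.[I-] | intermediate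
6 | methyl (4S)-2,2-dimethyl-1,3-dioxolane-4-carboxylate | COC(=O)[C@@H]1COC(C)(C)O1 | starting material
7 | methyl (4S)-2-(4-methoxyphenyl)-1,3-dioxolane-4-carboxylate (both acetal epimers) | COC(=O)[C@@H]1COC(c2ccc(OC)cc2)O1 | intermediate
8 | (4S)-N-methoxy-2-(4-methoxyphenyl)-N-methyl-1,3-dioxolane-4-carboxamide (not isolated) | CON(C)C(=O)[C@@H]1COC(c2ccc(OC)cc2)O1 | intermediate
9 | 1-[(4S)-2-(4-methoxyphenyl)-1,3-dioxolan-4-yl]ethan-1-one | CC(=O)[C@@H]1COC(c2ccc(OC)cc2)O1 | intermediate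
10 | (2E)-3-methyl-6-(triphenylphosphoranylidene)hex-2-en-1-yl acetate (ylide, not isolated) | CC(=O)OC/C=C(\C)CCC=P(c1ccccc1)(c1ccccc1)c1ccccc1 | intermediate
11 | (2E,6Z)-7-[(4R)-2-(4-methoxyphenyl)-1,3-dioxolan-4-yl]-3-methylocta-2,6-dien-1-yl acetate | CC(=O)OC/C=C(\C)CC/C=C(C)\[C@@H]1COC(c2ccc(OC)cc2)O1 | intermediate
12 | (2E,6Z,8R)-8-[(4-methoxyphenyl)methoxy]-3,7-dimethylnona-2,6-diene-1,9-diol | OC/C=C(\C)CC/C=C(C)\[C@H](CO)OCc1ccc(OC)cc1 | intermediate
13 | (2E,6Z,8R)-9-hydroxy-8-[(4-methoxyphenyl)methoxy]-3,7-dimethylnona-2,6-dienal | O=C/C=C(\C)CC/C=C(C)\[C@H](CO)OCc1ccc(OC)cc1 | intermediate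
14 | (2E,6Z,8R)-8-[(4-methoxyphenyl)methoxy]-3,7-dimethyl-9-[(triethylsilyl)oxy]nona-2,6-dienal | O=C/C=C(\C)CC/C=C(C)\[C@H](CO[Si](CC)(CC)CC)OCc1ccc(OC)cc1 | intermediate
15 | (3S,4E,8Z,10R)-10-[(4-methoxyphenyl)methoxy]-5,9-dimethyl-11-[(triethylsilyl)oxy]undeca-1,4,8-trien-3-ol (present as its zinc alkoxide, not isolated) | C=C[C@H](O)/C=C(\C)CC/C=C(C)\[C@H](CO[Si](CC)(CC)CC)OCc1ccc(OC)cc1 | intermediate
16 | (1S)-1-[(2R,3R)-3-{(3Z,5R)-5-[(4-methoxyphenyl)methoxy]-4-methyl-6-[(triethylsilyl)oxy]hex-3-en-1-yl}-3-methyloxiran-2-yl]prop-2-en-1-ol | C=C[C@H](O)[C@H]1O[C@]1(C)CC/C=C(C)\[C@H](CO[Si](CC)(CC)CC)OCc1ccc(OC)cc1 | intermediate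
17 | 2-(bromomethyl)prop-2-enoic acid | OC(=O)C(=C)CBr | starting material
18 | (1S)-1-[(2R,3R)-3-{(3Z,5R)-5-[(4-methoxyphenyl)methoxy]-4-methyl-6-[(triethylsilyl)oxy]hex-3-en-1-yl}-3-methyloxiran-2-yl]prop-2-en-1-yl 2-(bromomethyl)prop-2-enoate | C=C[C@H](OC(=O)C(=C)CBr)[C@H]1O[C@]1(C)CC/C=C(C)\[C@H](CO[Si](CC)(CC)CC)OCc1ccc(OC)cc1 | intermediate
19 | (5S)-3-(bromomethyl)-5-[(2R,3R)-3-{(3Z,5R)-5-[(4-methoxyphenyl)methoxy]-4-methyl-6-[(triethylsilyl)oxy]hex-3-en-1-yl}-3-methyloxiran-2-yl]furan-2(5H)-one | O=C1O[C@@H](C=C1CBr)[C@H]2O[C@]2(C)CC/C=C(C)\[C@H](CO[Si](CC)(CC)CC)OCc1ccc(OC)cc1 | intermediate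
20 | (5S)-3-(bromomethyl)-5-[(2R,3R)-3-{(3Z,5R)-6-hydroxy-5-[(4-methoxyphenyl)methoxy]-4-methylhex-3-en-1-yl}-3-methyloxiran-2-yl]furan-2(5H)-one | O=C1O[C@@H](C=C1CBr)[C@H]2O[C@]2(C)CC/C=C(C)\[C@H](CO)OCc1ccc(OC)cc1 | intermediate
21 | (2R,3Z)-6-{(2R,3R)-3-[(2S)-4-(bromomethyl)-5-oxo-2,5-dihydrofuran-2-yl]-2-methyloxiran-2-yl}-2-[(4-methoxyphenyl)methoxy]-3-methylhex-3-enal | O=C1O[C@@H](C=C1CBr)[C@H]2O[C@]2(C)CC/C=C(C)\[C@H](C=O)OCc1ccc(OC)cc1 | intermediate
22 | allylindium dibromide of 21 (trivalent indium on C13, not isolated) | O=C1O[C@@H](C=C1C[In](Br)Br)[C@H]2O[C@]2(C)CC/C=C(C)\[C@H](C=O)OCc1ccc(OC)cc1 | intermediate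
23 | (1(10)Z,4R,5R,6S,7R,8R,9R)-4,5-epoxy-8-hydroxy-9-[(4-methoxyphenyl)methoxy]germacra-1(10),11(13)-dien-12,6-olide | C=C1C(=O)O[C@H]2[C@H]1[C@@H](O)[C@H](OCc1ccc(OC)cc1)/C(C)=C\CC[C@@]1(C)O[C@H]21 | intermediate
24 | 3-methylbut-2-enoic acid | CC(C)=CC(=O)O | starting material
25 | (1(10)Z,4R,5R,6S,7R,8R,9R)-4,5-epoxy-9-[(4-methoxyphenyl)methoxy]-8-(3-methylbut-2-enoyloxy)germacra-1(10),11(13)-dien-12,6-olide | C=C1C(=O)O[C@H]2[C@H]1[C@@H](OC(=O)C=C(C)C)[C@H](OCc1ccc(OC)cc1)/C(C)=C\CC[C@@]1(C)O[C@H]21 | intermediate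
26 | (1(10)Z,4R,5R,6S,7R,8R,9R)-4,5-epoxy-9-hydroxy-8-(3-methylbut-2-enoyloxy)germacra-1(10),11(13)-dien-12,6-olide, CNP0188779.3 | C=C1C(=O)O[C@H]2[C@H]1[C@@H](OC(=O)C=C(C)C)[C@H](O)/C(C)=C\CC[C@@]1(C)O[C@H]21 | target

## Step count and risks

Total step count: 17. Longest linear sequence: 15 steps (steps 1–3, then 6–17, from geranyl acetate 1); the glycerate branch (steps 4–5) joins at step 6.

**Risk 1, step 15 (ring closure).** Possible failures are oligomerisation, protonation of 22 to the 3-methylbutenolide, and addition on the wrong face of C7. The fallback sets out from 19 and comes back at 23. The bromide of 19 is exchanged for acetate (KOAc, 18-crown-6, MeCN) to give the acetoxymethyl butenolide silyl ether F1. HF·pyridine then gives the acetoxymethyl butenolide alcohol F2, and Dess–Martin oxidation gives the acetoxymethyl butenolide aldehyde F3. The ring is closed by palladium-catalysed allyl polarity inversion: Pd(PPh3)4 (zerovalent palladium, 5 mol %) ionises the allylic acetate to a π-allylpalladium species, Et2Zn turns it into a nucleophilic allylzinc, and this adds through C7 to the aldehyde under homogeneous high dilution (THF, 0.002 M) to give 23.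

**Risk 2, step 12 (metathesis of the bromomethyl acrylate).** The hindered, electron-poor 1,1-disubstituted alkene may react slowly, and the allylic bromide may shorten catalyst life. The fallback sets out from 16 and comes back at 19, installing C13 after the ring is made. Compound 16 is acylated with acryloyl chloride (i-Pr2NEt, CH2Cl2, −20 °C) to the acrylate ester F4. Ring-closing metathesis (second-generation Grubbs catalyst, CH2Cl2, 40 °C) gives the 3-unsubstituted butenolide F5. Morita–Baylis–Hillman hydroxymethylation (aqueous formaldehyde, imidazole, THF/H2O) gives the 3-(hydroxymethyl)butenolide F6, and CBr4/PPh3 converts it into 19.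

**Risk 3, step 10 (one-pot vinylation and epoxidation).** The enantioselectivity at C6 or the threo selectivity may be too low on this substrate. The fallback sets out from 14 and comes back at 16, replacing catalytic asymmetric addition by resolution and a separate directed epoxidation. Vinylmagnesium bromide (THF, −78 °C) adds to 14 to give the C3-epimeric dienol mixture F7. Sharpless kinetic resolution (Ti(OiPr)4, D-(−)-diisopropyl tartrate, t-BuOOH 0.6 equiv, 4 Å molecular sieves, CH2Cl2, −20 °C) consumes the 3R epimer as the erythro epoxy alcohol F8, which is separated, and leaves the 3S dienol 15, isolated this time. Tartrate-free directed epoxidation of 15 (t-BuOOH, Ti(OiPr)4, CH2Cl2, 0 °C) then gives 16.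

## Further compounds

F1 | step 15 | (5S)-3-(acetoxymethyl)-5-[(2R,3R)-3-{(3Z,5R)-5-[(4-methoxyphenyl)methoxy]-4-methyl-6-[(triethylsilyl)oxy]hex-3-en-1-yl}-3-methyloxiran-2-yl]furan-2(5H)-one | O=C1O[C@@H](C=C1COC(C)=O)[C@H]2O[C@]2(C)CC/C=C(C)\[C@H](CO[Si](CC)(CC)CC)OCc1ccc(OC)cc1
F2 | step 15 | (5S)-3-(acetoxymethyl)-5-[(2R,3R)-3-{(3Z,5R)-6-hydroxy-5-[(4-methoxyphenyl)methoxy]-4-methylhex-3-en-1-yl}-3-methyloxiran-2-yl]furan-2(5H)-one | O=C1O[C@@H](C=C1COC(C)=O)[C@H]2O[C@]2(C)CC/C=C(C)\[C@H](CO)OCc1ccc(OC)cc1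
F3 | step 15 | (2R,3Z)-6-{(2R,3R)-3-[(2S)-4-(acetoxymethyl)-5-oxo-2,5-dihydrofuran-2-yl]-2-methyloxiran-2-yl}-2-[(4-methoxyphenyl)methoxy]-3-methylhex-3-enal | O=C1O[C@@H](C=C1COC(C)=O)[C@H]2O[C@]2(C)CC/C=C(C)\[C@H](C=O)OCc1ccc(OC)cc1
F4 | step 12 | (1S)-1-[(2R,3R)-3-{(3Z,5R)-5-[(4-methoxyphenyl)methoxy]-4-methyl-6-[(triethylsilyl)oxy]hex-3-en-1-yl}-3-methyloxiran-2-yl]prop-2-en-1-yl prop-2-enoate | C=C[C@H](OC(=O)C=C)[C@H]1O[C@]1(C)CC/C=C(C)\[C@H](CO[Si](CC)(CC)CC)OCc1ccc(OC)cc1
F5 | step 12 | (5S)-5-[(2R,3R)-3-{(3Z,5R)-5-[(4-methoxyphenyl)methoxy]-4-methyl-6-[(triethylsilyl)oxy]hex-3-en-1-yl}-3-methyloxiran-2-yl]furan-2(5H)-one | O=C1O[C@@H](C=C1)[C@H]2O[C@]2(C)CC/C=C(C)\[C@H](CO[Si](CC)(CC)CC)OCc1ccc(OC)cc1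
F6 | step 12 | (5S)-3-(hydroxymethyl)-5-[(2R,3R)-3-{(3Z,5R)-5-[(4-methoxyphenyl)methoxy]-4-methyl-6-[(triethylsilyl)oxy]hex-3-en-1-yl}-3-methyloxiran-2-yl]furan-2(5H)-one | O=C1O[C@@H](C=C1CO)[C@H]2O[C@]2(C)CC/C=C(C)\[C@H](CO[Si](CC)(CC)CC)OCc1ccc(OC)cc1
F7 | step 10 | (3RS,4E,8Z,10R)-10-[(4-methoxyphenyl)methoxy]-5,9-dimethyl-11-[(triethylsilyl)oxy]undeca-1,4,8-trien-3-ol | C=CC(O)/C=C(\C)CC/C=C(C)\[C@H](CO[Si](CC)(CC)CC)OCc1ccc(OC)cc1
F8 | step 10 | (1R)-1-[(2R,3R)-3-{(3Z,5R)-5-[(4-methoxyphenyl)methoxy]-4-methyl-6-[(triethylsilyl)oxy]hex-3-en-1-yl}-3-methyloxiran-2-yl]prop-2-en-1-ol | C=C[C@@H](O)[C@H]1O[C@]1(C)CC/C=C(C)\[C@H](CO[Si](CC)(CC)CC)OCc1ccc(OC)cc1
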